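In a one-step world with a rate proportional to [reagent], doubling the reagent charge at one [starting material] doubles the early [target]. The eta and beta runs test this at the same [starting material].

| flask | starting material | reagent | time |
|---|---|---|---|
| eta | 0.200 M | 0.240 M |  |
| beta | 0.200 M | 0.480 M |  |
| epsilon | 0.800 M | 0.240 M | 20 min |

| run | time / min | [target] / M |
|---|---|---|
| eta run | 2.5 | 0.0256 |
| eta run | 5.0 | 0.0527 |
| eta run | 7.5 | 0.0725 |
| eta run | 10 | 0.0865 |
| eta run | 12 | 0.0968 |
| eta run | 15 | 0.1076 |
| eta run | 18 | 0.1152 |
| eta run | 20 | 0.1210 |
| beta run | 2.5 | 0.0343 |
| beta run | 5.0 | 0.0707 |
| beta run | 7.5 | 0.0957 |
| beta run | 10 | 0.1152 |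
| beta run | 12 | 0.1275 |
| beta run | 15 | 0.1433 |
| beta run | 18 | 0.1543 |
| beta run | 20 | 0.1609 |

(scatter of a reading: 6 × 10⁻⁴ M)

- Overall: starting material + reagent -> target.
- Constant volume, constant temperature.
- What is held in complexes is read along with the free species.
- "The second partner" is reagent.
- An order is taken over about fifteen percent of the charge, up and down.

* apparent order in [reagent] of the starting rate, round the charge of the eta run (the rate where two percent of its starting material have turned into target)
* target in the epsilon run at 20 min, as a share of the starting material charged

Read the two target columns against each other, row by row. At 5.0 min the beta run holds 1.34 times the [target] of the eta run. Call this the same-clock ratio, [target] in the beta run over [target] in the eta run at one time. At 2.5 min it reads 1.34, at 10 min 1.33 and at 20 min 1.33, so the column of ratios is nearly constant and can be frozen.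

The frozen ratio gives an apparent order in [reagent]: its logarithm over the logarithm of the ratio of the charges, 0.424. I commit to this reading for the eta charge, taking the order across the doubling as the order round that charge.

The ratio says nothing about the epsilon run, because both runs hold [starting material] at 0.200 M. There I commit to a ceiling. The reagent is the limiting reagent, at 0.240 M against 0.800 M, so with one reagent per target the share stays below 30.0 %.

The forecast gives 0.55 and 23.5 %. It sets its order higher than mine, “slightly above the 0.44 averaged across” the doubling.

The flask gives an order of 0.44, closer to my 0.424 than to 0.55, and a share of 22.5 %, below the ceiling.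

    starting material ⇌ intermediate + by-product (0.1908 min⁻¹, 12.48 L mol⁻¹ min⁻¹)
    intermediate + reagent → target (4.212 L mol⁻¹ min⁻¹)
    2 starting material ⇌ idle substrate dimer, settled at all times (4.350 L mol⁻¹)
    reagent + by-product ⇌ reagent-by-product salt, settled at all times (4.320 L mol⁻¹)

Through both runs, starting material split into intermediate and by-product, and the intermediate either rejoined by-product or met reagent to give target. Meanwhile the idle substrate dimer stood beside the free starting material, and by-product, as it formed, held reagent as reagent-by-product salt. Carried to the beta run, the ratio 1.34 sets target equal to half of the starting material charged against 0.0745 M of target in the eta run, which the eta readings place at 7.86 min, and the beta run reached that amount of target at 8.07 min.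

The earlier runs and the new flask were generated by integration with constants of no real substance; the scatter is artificial.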